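**Retrosynthetic overview**
1. Ring numbering: C1 = stereocentre, C2H2, C3H=C4(CO2Me), C5H2, C6H2, C7H=C8(Me), C9H2, C10H2, C11H=C12(Me), C13H2, C14H2. Side chain: C15(Me)=C16H–C17H2–C18H=C19Me2.
2. 19 ⇒ (C3–H to C3–B) macrocyclic β-boryl acrylate 18 ⇒ (C4–C5) acyclic ynoate 15. The terminal diene of 15 is hydroborated, then a phosphine-catalysed anti-carboboration closes the ring. The only carbocycle (14-membered) forms by contraction of a transient 17-membered B–O-linked ring.
3. Enabling feature: ring atom C4 is the α-carbon of an enoate whose β-carbon C3 carries only H. The ring bonds C3–C2 and C4–C5 are cis on C3=C4, which equals an anti addition of C5 and H to a C3≡C4 ynoate. C5H2–C6H2 next to the C7=C8 alkene is the hydroboration retron of a C5=C6–C7=C8 diene.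
4. 15 ⇒ aldehyde at C3 (alkyne homologation, carboxylation) and enal at C6 (methylenation). C1 and the (E)-C15=C16 alkene ⇒ Johnson–Claisen 1,3-chirality transfer from the (R)-C16 carbinol 6.
5. 6 ⇒ allylboration and cross-metathesis on the C16 enal 4 ⇒ allylic oxidation of (E,E)-farnesol, which supplies C6–C16 and both ring (E)-C(Me)=CH alkenes.

Key step: step 11

Remark: all reagents named under the conditions are taken to be commercial. The allylborane of step 3 is defined by its origin from (−)-α-pinene, because the sign convention for this reagent is not uniform.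

Step 1
Reactants: 1 (2E,6E)-farnesol
Product: 2 (2E,6E)-farnesyl tert-butyldimethylsilyl ether
Conditions: TBSCl, imidazole, CH2Cl2, 0 °C to rt
Reagents that add atoms: TBSCl, CC(C)(C)[Si](C)(C)Cl
Why: Standard silylation of a primary allylic alcohol; the ether masks the C6 oxygen and its inductive effect lowers the reactivity of the C7=C8 alkene in the next step.

Step 2
Reactants: 2 (2E,6E)-farnesyl tert-butyldimethylsilyl ether
Product: 4 (2E,6E,10E)-12-(tert-butyldimethylsilyloxy)-2,6,10-trimethyldodeca-2,6,10-trienal, via allylic alcohol 3 (not isolated)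
Conditions: SeO2 (cat.), t-BuOOH, salicylic acid (cat.), CH2Cl2, 0 °C to rt; crude mixture, MnO2, CH2Cl2, rt
Reagents that add atoms: tert-butyl hydroperoxide, CC(C)(C)OO
Why: Catalytic SeO2 allylic oxidation (ene reaction, then [2,3]-shift) should pick the (E)-methyl group of the terminal, most electron-rich and least hindered trisubstituted alkene, and MnO2 converges the alcohol/aldehyde mixture on the (E)-enal.

Step 3
Reactants: 4 (2E,6E,10E)-12-(tert-butyldimethylsilyloxy)-2,6,10-trimethyldodeca-2,6,10-trienal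
Product: 5 (4R,5E,9E,13E)-15-(tert-butyldimethylsilyloxy)-5,9,13-trimethylpentadeca-1,5,9,13-tetraen-4-ol
Conditions: (+)-Ipc2BOMe [from (−)-α-pinene], allylMgBr, Et2O, −78 °C to rt; 4, −78 °C; NaOH, H2O2, 0 °C to rt
Reagents that add atoms: allylmagnesium bromide, C=CC[Mg]Br
Why: Brown allylboration through a closed chair transition state, in which the isopinocampheyl groups from (−)-α-pinene direct the allyl group to the Re face of the enal and so should set (R)-C16.

Step 4
Reactants: 5 (4R,5E,9E,13E)-15-(tert-butyldimethylsilyloxy)-5,9,13-trimethylpentadeca-1,5,9,13-tetraen-4-ol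
Product: 6 (5R,6E,10E,14E)-16-(tert-butyldimethylsilyloxy)-2,6,10,14-tetramethylhexadeca-2,6,10,14-tetraen-5-ol
Conditions: Grubbs second-generation catalyst (cat.), 1,4-benzoquinone (cat.), 2-methyl-2-butene/CH2Cl2, 35 °C
Reagents that add atoms: 2-methyl-2-butene, CC=C(C)C
Why: Olefin cross-metathesis in which only the monosubstituted alkene engages readily and takes up the isopropylidene unit of the excess 2-methyl-2-butene, while the trisubstituted alkenes are far slower partners and C16 is untouched.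

Step 5
Reactants: 6 (5R,6E,10E,14E)-16-(tert-butyldimethylsilyloxy)-2,6,10,14-tetramethylhexadeca-2,6,10,14-tetraen-5-ol
Product: 8 ethyl (3R,4E)-3-[(3E,7E)-9-(tert-butyldimethylsilyloxy)-3,7-dimethylnona-3,7-dienyl]-4,8-dimethylnona-4,7-dienoate, via ketene acetal 7 (not isolated)
Conditions: MeC(OEt)3, EtCO2H (cat.), xylene, 140 °C, EtOH distilled off
Reagents that add atoms: triethyl orthoacetate, CC(OCC)(OCC)OCC
Why: Johnson–Claisen rearrangement through a chair transition state with the C17 chain equatorial, which should give the (E)-C15=C16 alkene and pass the (R)-C16 configuration suprafacially across the (E)-C1=C15 alkene to (R)-C1.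

Step 6
Reactants: 8 ethyl (3R,4E)-3-[(3E,7E)-9-(tert-butyldimethylsilyloxy)-3,7-dimethylnona-3,7-dienyl]-4,8-dimethylnona-4,7-dienoate
Product: 9 ethyl (3R,4E)-3-[(3E,7E)-9-hydroxy-3,7-dimethylnona-3,7-dienyl]-4,8-dimethylnona-4,7-dienoate
Conditions: TBAF, AcOH, THF, 0 °C to rt
Reagents that add atoms: none
Why: Fluoride-driven desilylation; the acetic acid buffer protects the ethyl ester, and no stereocentre is involved.

Step 7
Reactants: 9 ethyl (3R,4E)-3-[(3E,7E)-9-hydroxy-3,7-dimethylnona-3,7-dienyl]-4,8-dimethylnona-4,7-dienoate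
Product: 11 ethyl (3R,4E)-3-[(3E,7E)-3,7-dimethyldeca-3,7,9-trienyl]-4,8-dimethylnona-4,7-dienoate, via enal 10 (not isolated)
Conditions: MnO2, CH2Cl2, rt, filtration; MePPh3Br, KOt-Bu, THF, 0 °C, then crude 10, −78 to 0 °C
Reagents that add atoms: methyltriphenylphosphonium bromide, C[P+](c1ccccc1)(c1ccccc1)c1ccccc1.[Br-]
Why: MnO2 oxidises only the allylic alcohol, and the Wittig methylenation of the (E)-enal adds C5 while keeping the C7=C8 geometry, the aldehyde reacting far faster than the ethyl ester.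

Step 8
Reactants: 11 ethyl (3R,4E)-3-[(3E,7E)-3,7-dimethyldeca-3,7,9-trienyl]-4,8-dimethylnona-4,7-dienoate
Product: 12 (3R,4E)-3-[(3E,7E)-3,7-dimethyldeca-3,7,9-trienyl]-4,8-dimethylnona-4,7-dienal
Conditions: DIBAL-H, CH2Cl2, −78 °C; aq. Rochelle salt
Reagents that add atoms: none
Why: Partial ester reduction that stops at the aluminium hemiacetal, which is stable at −78 °C; C1 is β to the carbonyl group and cannot epimerise.

Step 9
Reactants: 12 (3R,4E)-3-[(3E,7E)-3,7-dimethyldeca-3,7,9-trienyl]-4,8-dimethylnona-4,7-dienal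
Product: 13 (3E,7E,11R,12E)-4,8,12,16-tetramethyl-11-(prop-2-ynyl)heptadeca-1,3,7,12,15-pentaene
Conditions: dimethyl (1-diazo-2-oxopropyl)phosphonate, K2CO3, MeOH, 0 °C to rt
Reagents that add atoms: dimethyl (1-diazo-2-oxopropyl)phosphonate, CC(=O)C(=[N+]=[N-])P(=O)(OC)OC
Why: Ohira–Bestmann homologation (olefination to a diazoalkene, loss of N2, 1,2-H shift) turns the C3 aldehyde into the C3≡C4 alkyne under mild base that leaves the polyene and C1 alone.

Step 10
Reactants: 13 (3E,7E,11R,12E)-4,8,12,16-tetramethyl-11-(prop-2-ynyl)heptadeca-1,3,7,12,15-pentaene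
Product: 15 methyl (5R,6E)-5-[(3E,7E)-3,7-dimethyldeca-3,7,9-trienyl]-6,10-dimethylundeca-6,9-dien-2-ynoate, via lithium acetylide 14 (not isolated)
Conditions: n-BuLi, THF, −78 °C; ClCO2Me, −78 to 0 °C
Reagents that add atoms: methyl chloroformate, COC(=O)Cl
Why: Deprotonation of the only acidic C–H and acylation of the acetylide with a chloroformate is the standard route to 2-alkynoates and touches no alkene.

Step 11
Reactants: 15 methyl (5R,6E)-5-[(3E,7E)-3,7-dimethyldeca-3,7,9-trienyl]-6,10-dimethylundeca-6,9-dien-2-ynoate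
Product: 18 methyl (1E,4R,7E,11E)-2-(9-borabicyclo[3.3.1]nonan-9-yl)-7,11-dimethyl-4-[(2E)-6-methylhepta-2,5-dien-2-yl]cyclotetradeca-1,7,11-triene-1-carboxylate, via B-alkyl-9-BBN 16 (not isolated), via borate allenolate 17 (not isolated)
Conditions: 9-BBN-H (1.0 equiv), THF, 0 °C to rt; then syringe-pump addition to PBu3 (30 mol %) in THF, 65 °C, final ca. 1 mM
Reagents that add atoms: 9-borabicyclo[3.3.1]nonane, B1C2CCCC1CCC2
Why: Proposed new method: the closest known reaction type is the intermolecular trialkylphosphine-catalysed anti-carboboration of alkynoates with B-alkyl-9-BBN reagents (alkyl to the α-carbon, boron to the β-carbon), proposed here for the first time in a ring-closing mode. Mechanism: 9-BBN-H first adds to the monosubstituted C5=C6 end of the diene to give 16; the boron then binds the ester carbonyl reversibly, PBu3 adds to C3, and in the resulting 17-membered phosphonium allenolate borate 17 the C5 group shifts from boron to the sp carbon C4 through a five-membered transition state, after which the ylide carbon C3 attacks boron to form an oxaborole ate complex that expels PBu3. Ring closure: the 14-membered carbocycle forms in a formal 14-endo-dig mode by transannular contraction of the 17-membered B–O-linked ring. No stereocentre is created; the C3=C4 geometry is controlled by the five-membered oxaborole, which forces boron and the ester carbon to be cis and hence C2 and C5 to be cis, and C1 should be spared because the aprotic medium offers no proton shuttle for ynoate-to-dienoate isomerisation. The step needs (i) site-selective hydroboration, secured by the single monosubstituted alkene beside four trisubstituted alkenes and an electron-poor alkyne, (ii) intra- over intermolecular alkyl transfer, secured by slow addition at about 1 mM, by the reversible B–O binding and by the three (E)-alkenes that stiffen the tether, and (iii) migration of the primary C5 rather than a B–C bond of the bicycle, as in the known intermolecular reaction.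

Step 12
Reactants: 18 methyl (1E,4R,7E,11E)-2-(9-borabicyclo[3.3.1]nonan-9-yl)-7,11-dimethyl-4-[(2E)-6-methylhepta-2,5-dien-2-yl]cyclotetradeca-1,7,11-triene-1-carboxylate
Product: 19 methyl (1E,4R,7E,11E)-7,11-dimethyl-4-[(2E)-6-methylhepta-2,5-dien-2-yl]cyclotetradeca-1,7,11-triene-1-carboxylate (target)
Conditions: AcOH, THF, 60 °C
Reagents that add atoms: none
Why: Protonolysis of an alkenylborane by a carboxylic acid runs through a six-membered transition state with retention, so H should replace boron cis to the ester and give the (E)-enoate, while the weak acid leaves the trisubstituted alkenes and C1 untouched.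

**Compound list**
1 | (2E,6E)-farnesol | CC(C)=CCC/C(C)=C/CC/C(C)=C/CO | starting material
2 | (2E,6E)-farnesyl tert-butyldimethylsilyl ether | CC(C)=CCC/C(C)=C/CC/C(C)=C/CO[Si](C)(C)C(C)(C)C | intermediate
3 | (2E,6E,10E)-12-(tert-butyldimethylsilyloxy)-2,6,10-trimethyldodeca-2,6,10-trien-1-ol | OC/C(C)=C/CC/C(C)=C/CC/C(C)=C/CO[Si](C)(C)C(C)(C)C | intermediate
4 | (2E,6E,10E)-12-(tert-butyldimethylsilyloxy)-2,6,10-trimethyldodeca-2,6,10-trienal | O=C/C(C)=C/CC/C(C)=C/CC/C(C)=C/CO[Si](C)(C)C(C)(C)C | intermediate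
5 | (4R,5E,9E,13E)-15-(tert-butyldimethylsilyloxy)-5,9,13-trimethylpentadeca-1,5,9,13-tetraen-4-ol | C=CC[C@@H](O)/C(C)=C/CC/C(C)=C/CC/C(C)=C/CO[Si](C)(C)C(C)(C)C | intermediate
6 | (5R,6E,10E,14E)-16-(tert-butyldimethylsilyloxy)-2,6,10,14-tetramethylhexadeca-2,6,10,14-tetraen-5-ol | CC(C)=CC[C@@H](O)/C(C)=C/CC/C(C)=C/CC/C(C)=C/CO[Si](C)(C)C(C)(C)C | intermediate
7 | ethyl ketene acetal of 6 (1-ethoxyvinyl ether at C16) | CC(C)=CC[C@@H](OC(=C)OCC)/C(C)=C/CC/C(C)=C/CC/C(C)=C/CO[Si](C)(C)C(C)(C)C | intermediate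
8 | ethyl (3R,4E)-3-[(3E,7E)-9-(tert-butyldimethylsilyloxy)-3,7-dimethylnona-3,7-dienyl]-4,8-dimethylnona-4,7-dienoate | CCOC(=O)C[C@H](/C(C)=C/CC=C(C)C)CC/C(C)=C/CC/C(C)=C/CO[Si](C)(C)C(C)(C)C | intermediate
9 | ethyl (3R,4E)-3-[(3E,7E)-9-hydroxy-3,7-dimethylnona-3,7-dienyl]-4,8-dimethylnona-4,7-dienoate | CCOC(=O)C[C@H](/C(C)=C/CC=C(C)C)CC/C(C)=C/CC/C(C)=C/CO | intermediate
10 | ethyl (3R,4E)-3-[(3E,7E)-3,7-dimethyl-9-oxonona-3,7-dienyl]-4,8-dimethylnona-4,7-dienoate | CCOC(=O)C[C@H](/C(C)=C/CC=C(C)C)CC/C(C)=C/CC/C(C)=C/C=O | intermediate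
11 | ethyl (3R,4E)-3-[(3E,7E)-3,7-dimethyldeca-3,7,9-trienyl]-4,8-dimethylnona-4,7-dienoate | CCOC(=O)C[C@H](/C(C)=C/CC=C(C)C)CC/C(C)=C/CC/C(C)=C/C=C | intermediate
12 | (3R,4E)-3-[(3E,7E)-3,7-dimethyldeca-3,7,9-trienyl]-4,8-dimethylnona-4,7-dienal | O=CC[C@H](/C(C)=C/CC=C(C)C)CC/C(C)=C/CC/C(C)=C/C=C | intermediate
13 | (3E,7E,11R,12E)-4,8,12,16-tetramethyl-11-(prop-2-ynyl)heptadeca-1,3,7,12,15-pentaene | C#CC[C@H](/C(C)=C/CC=C(C)C)CC/C(C)=C/CC/C(C)=C/C=C | intermediate
14 | lithium acetylide of 13 | [Li]C#CC[C@H](/C(C)=C/CC=C(C)C)CC/C(C)=C/CC/C(C)=C/C=C | intermediate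
15 | methyl (5R,6E)-5-[(3E,7E)-3,7-dimethyldeca-3,7,9-trienyl]-6,10-dimethylundeca-6,9-dien-2-ynoate | COC(=O)C#CC[C@H](/C(C)=C/CC=C(C)C)CC/C(C)=C/CC/C(C)=C/C=C | intermediate
16 | methyl (5R,6E)-5-[(3E,7E)-10-(9-borabicyclo[3.3.1]nonan-9-yl)-3,7-dimethyldeca-3,7-dienyl]-6,10-dimethylundeca-6,9-dien-2-ynoate | COC(=O)C#CC[C@H](/C(C)=C/CC=C(C)C)CC/C(C)=C/CC/C(C)=C/CCB1C2CCCC1CCC2 | intermediate
17 | 17-membered zwitterion: C3-tributylphosphonium allenolate with its oxygen bound to the C5-bearing borate | COC1=C=C([P+](CCCC)(CCCC)CCCC)C[C@H](/C(C)=C/CC=C(C)C)CC/C(C)=C/CC/C(C)=C/CC[B-]2(O1)C3CCCC2CCC3 | intermediate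
18 | methyl (1E,4R,7E,11E)-2-(9-borabicyclo[3.3.1]nonan-9-yl)-7,11-dimethyl-4-[(2E)-6-methylhepta-2,5-dien-2-yl]cyclotetradeca-1,7,11-triene-1-carboxylate (boron cis to the ester, C=O to B chelate) | COC(=O)/C1=C(\B2C3CCCC2CCC3)/C[C@H](/C(C)=C/CC=C(C)C)CC/C(C)=C/CC/C(C)=C/CC1 | intermediate
19 | methyl (1E,4R,7E,11E)-7,11-dimethyl-4-[(2E)-6-methylhepta-2,5-dien-2-yl]cyclotetradeca-1,7,11-triene-1-carboxylate | COC(=O)/C1=C/C[C@H](/C(C)=C/CC=C(C)C)CC/C(C)=C/CC/C(C)=C/CC1 | target

**Total step count:** 12. **Longest linear sequence:** 12 steps (1 to 19).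

**Steps most likely to fail**

1. Step 11. Three processes threaten it:
   - Alkyl transfer between two molecules may outrun the transannular shift and lead to oligomerisation.
   - The phosphine may trigger ynoate-to-dienoate isomerisation, which would erase C1.
   - The hydroboration may stray onto the ynoate.

   Fallback (known chemistry): it sets out from aldehyde 12 and comes back at 19.
   - A Wittig olefination of 12 uses the iodo ylide made from Ph3P=CHCO2Me and NIS. It should give methyl (2Z,5R,6E)-5-[(3E,7E)-3,7-dimethyldeca-3,7,9-trienyl]-2-iodo-6,10-dimethylundeca-2,6,9-trienoate F1, with iodine cis to C2.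
   - 9-BBN-H then adds to the terminal diene carbon to give the B-alkyl-9-BBN iodoenoate F2.
   - An intramolecular B-alkyl Suzuki–Miyaura coupling follows (Pd(dppf)Cl2, AsPh3, Cs2CO3, DMF/THF/H2O, slow addition at high dilution). It forms the same C4–C5 bond with retention at C4 and gives 19 directly.

2. Step 12. The carbonyl-chelated, electron-poor alkenylborane may resist protonolysis, and forcing conditions may erode the alkene geometry or protonate the polyene.

   Fallback: it sets out from 18 and comes back at 19, and it replaces protonolysis by an oxidation/reduction detour.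
   - NaBO3 in THF/H2O oxidises the C3–B bond to the macrocyclic β-keto ester F3. C4 forms as an epimeric mixture, which does not matter.
   - Tf2O, LiOTf and Et3N in CH2Cl2 act through the lithium-chelated enolate to give the (Z)-enol triflate F4, with OTf cis to the ester.
   - Pd(OAc)2, PPh3, HCO2H and Et3N in DMF replace OTf by H with retention.

3. Step 4. The ruthenium alkylidene may attack a trisubstituted alkene and cut the chain, or ruthenium hydrides may isomerise the allylic alcohol.

   Fallback: it sets out from enal 4 and comes back at 6, bypassing steps 3 and 4.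
   - A prenylbarium reagent (prenyl chloride, Rieke barium, THF, −78 °C) adds at its α-carbon to give the racemic prenyl carbinol F5.
   - Dess–Martin periodinane gives the enone F6.
   - A Corey–Bakshi–Shibata reduction with the (S)-oxazaborolidine and catecholborane in toluene at −78 °C treats the α-methylalkenyl group as the large substituent and should give (R)-6.

**Further compounds**
F1 | step 11 | methyl (2Z,5R,6E)-5-[(3E,7E)-3,7-dimethyldeca-3,7,9-trienyl]-2-iodo-6,10-dimethylundeca-2,6,9-trienoate | COC(=O)/C(I)=C/C[C@H](/C(C)=C/CC=C(C)C)CC/C(C)=C/CC/C(C)=C/C=C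
F2 | step 11 | methyl (2Z,5R,6E)-5-[(3E,7E)-10-(9-borabicyclo[3.3.1]nonan-9-yl)-3,7-dimethyldeca-3,7-dienyl]-2-iodo-6,10-dimethylundeca-2,6,9-trienoate | COC(=O)/C(I)=C/C[C@H](/C(C)=C/CC=C(C)C)CC/C(C)=C/CC/C(C)=C/CCB1C2CCCC1CCC2
F3 | step 12 | methyl (4R,7E,11E)-7,11-dimethyl-4-[(2E)-6-methylhepta-2,5-dien-2-yl]-2-oxocyclotetradeca-7,11-diene-1-carboxylate | COC(=O)C1C(=O)C[C@H](/C(C)=C/CC=C(C)C)CC/C(C)=C/CC/C(C)=C/CC1
F4 | step 12 | methyl (1Z,4R,7E,11E)-7,11-dimethyl-4-[(2E)-6-methylhepta-2,5-dien-2-yl]-2-(trifluoromethylsulfonyloxy)cyclotetradeca-1,7,11-triene-1-carboxylate | COC(=O)/C1=C(\OS(=O)(=O)C(F)(F)F)/C[C@H](/C(C)=C/CC=C(C)C)CC/C(C)=C/CC/C(C)=C/CC1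
F5 | step 4 | racemic (6E,10E,14E)-16-(tert-butyldimethylsilyloxy)-2,6,10,14-tetramethylhexadeca-2,6,10,14-tetraen-5-ol | CC(C)=CCC(O)/C(C)=C/CC/C(C)=C/CC/C(C)=C/CO[Si](C)(C)C(C)(C)C
F6 | step 4 | (6E,10E,14E)-16-(tert-butyldimethylsilyloxy)-2,6,10,14-tetramethylhexadeca-2,6,10,14-tetraen-5-one | CC(C)=CCC(=O)/C(C)=C/CC/C(C)=C/CC/C(C)=C/CO[Si](C)(C)C(C)(C)C
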